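**Retrosynthetic overview**
1. Target ⇐ conjugate methylation at C4 of a cis-fused enone; the C9 tiglate comes from acylation of an axial C9–OH, itself from reduction of a C9 ketone.
2. Ring B ⇐ 6-exo acyl-radical closure C9→C10 onto a prochiral 4,4-disubstituted cyclohexa-2,5-dienone; this desymmetrisation sets C5 and C10 under control of C7/C8.
3. Side chain (C7 isopropenyl, C8–O) ⇐ catalytic asymmetric glyoxylate-ene reaction on a prenyl group, then Mitsunobu esterification with inversion at C8.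
4. Dienone ⇐ oxidative dearomatising allylation of p-cresol (the cresol methyl becomes the angular methyl), then cross-metathesis to the prenyl group.
5. Ring order: ring A (from the arene) first, ring B second.

Assumption: eremophilane numbering is used for positions (ring A = C1–C5, C10; ring B = C5–C10; ketone at C2); ethyl glyoxylate, (R)-2-methylbutanoic acid, tigloyl chloride and N-(phenylselanyl)phthalimide are bought.

**Step 1**
Reactants: 1 p-cresol; 2 allyltrimethylsilane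
Product: 3 4-methyl-4-(prop-2-en-1-yl)cyclohexa-2,5-dien-1-one
Conditions: PhI(OAc)2, (CF3)2CHOH, −15 °C
Reagents that add atoms: allyltrimethylsilane 2, C=CC[Si](C)(C)C
Why: Oxidative dearomatisation (oxidative Hosomi–Sakurai allylation): the iodine(III) reagent generates the HFIP-stabilised phenoxonium ion, which the allylsilane traps at the methyl-bearing para carbon to give the prochiral dienone (no stereocentre yet; moderate yield expected).

**Step 2**
Reactants: 3 4-methyl-4-(prop-2-en-1-yl)cyclohexa-2,5-dien-1-one; 4 2-methylbut-2-ene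
Product: 5 4-methyl-4-(3-methylbut-2-en-1-yl)cyclohexa-2,5-dien-1-one
Conditions: Grubbs II (5 mol %), 2-methylbut-2-ene/CH2Cl2, 40 °C
Reagents that add atoms: 2-methylbut-2-ene 4, CC=C(C)C
Why: Olefin cross-metathesis converts the terminal allyl group into the prenyl group, while the electron-poor dienone C=C bonds do not take part.

**Step 3**
Reactants: 5 4-methyl-4-(3-methylbut-2-en-1-yl)cyclohexa-2,5-dien-1-one; 6 ethyl glyoxylate
Product: 7 ethyl (2S,3R)-2-hydroxy-4-methyl-3-[(1-methyl-4-oxocyclohexa-2,5-dien-1-yl)methyl]pent-4-enoate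
Conditions: (S)-6,6'-Br2-BINOL/Ti(OiPr)2Cl2 (10 mol %), 4 Å MS, CH2Cl2, −30 °C
Reagents that add atoms: ethyl glyoxylate 6, CCOC(=O)C=O
Why: Catalytic asymmetric glyoxylate-ene reaction: the C–C bond forms at the less substituted alkene carbon with H transfer from a methyl (creating the isopropenyl group), the (S)-catalyst fixes the aldehyde face (2S) and the syn-selective transition state typical of BINOL–Ti with trisubstituted alkenes sets C7 as 3R; the dienone stays symmetric.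

**Step 4**
Reactants: 7 ethyl (2S,3R)-2-hydroxy-4-methyl-3-[(1-methyl-4-oxocyclohexa-2,5-dien-1-yl)methyl]pent-4-enoate; 8 (R)-2-methylbutanoic acid
Product: 9 ethyl (2R,3R)-4-methyl-2-{[(2R)-2-methylbutanoyl]oxy}-3-[(1-methyl-4-oxocyclohexa-2,5-dien-1-yl)methyl]pent-4-enoate
Conditions: PPh3, DIAD, toluene, 0 °C → rt
Reagents that add atoms: (R)-2-methylbutanoic acid 8, CC[C@@H](C)C(=O)O
Why: Mitsunobu esterification: SN2 displacement at the activated α-hydroxy-ester carbon inverts C8 (2S → 2R) and installs the final C8 ester in the same operation.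

**Step 5**
Reactants: 9 ethyl (2R,3R)-4-methyl-2-{[(2R)-2-methylbutanoyl]oxy}-3-[(1-methyl-4-oxocyclohexa-2,5-dien-1-yl)methyl]pent-4-enoate; 10 trimethyltin hydroxide
Product: 12 (2R,3R)-4-methyl-2-{[(2R)-2-methylbutanoyl]oxy}-3-[(1-methyl-4-oxocyclohexa-2,5-dien-1-yl)methyl]pent-4-enoic acid, via trimethylstannyl ester 11 (not isolated)
Conditions: Me3SnOH, ClCH2CH2Cl, 70 °C; then 5% aq. HCl
Reagents that add atoms: trimethyltin hydroxide 10, C[Sn](C)(C)O
Why: Mild chemoselective ester hydrolysis with trimethyltin hydroxide cleaves the unhindered, α-acyloxy-activated ethyl ester without touching the hindered secondary 2-methylbutanoate or epimerising C8.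

**Step 6**
Reactants: 12 (2R,3R)-4-methyl-2-{[(2R)-2-methylbutanoyl]oxy}-3-[(1-methyl-4-oxocyclohexa-2,5-dien-1-yl)methyl]pent-4-enoic acid; 13 N-(phenylselanyl)phthalimide
Product: 14 Se-phenyl (2R,3R)-4-methyl-2-{[(2R)-2-methylbutanoyl]oxy}-3-[(1-methyl-4-oxocyclohexa-2,5-dien-1-yl)methyl]pent-4-eneselenoate
Conditions: PBu3, CH2Cl2, −20 °C → rt
Reagents that add atoms: N-(phenylselanyl)phthalimide 13, O=C1c2ccccc2C(=O)N1[Se]c1ccccc1
Why: Phosphine-mediated selenoesterification (via the acyloxyphosphonium) under neutral conditions gives the acyl-radical precursor without releasing free selenol that could add to the dienone.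

**Step 7**
Reactants: 14 Se-phenyl (2R,3R)-4-methyl-2-{[(2R)-2-methylbutanoyl]oxy}-3-[(1-methyl-4-oxocyclohexa-2,5-dien-1-yl)methyl]pent-4-eneselenoate
Product: 15 (2R,3R,4aR,8aS)-4a-methyl-1,7-dioxo-3-(prop-1-en-2-yl)-1,2,3,4,4a,7,8,8a-octahydronaphthalen-2-yl (2R)-2-methylbutanoate
Conditions: Bu3SnH (syringe pump), AIBN, PhH (0.01 M), 80 °C
Reagents that add atoms: none
Why: Acyl-radical 6-exo-trig cyclisation onto one of the two diastereotopic enone arms: the new C9–C10 bond must form axially on the dienone ring, so the ring-B chair carries the C5 methyl equatorially, and only one arm lets both the C7 isopropenyl and the C8 acyloxy group sit equatorial (the other arm forces both axial with a 1,3-diaxial clash with C4), which sets C5 (R), the cis ring fusion at C10 (S) and the cis 5-methyl/7-isopropenyl relationship.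

**Step 8**
Reactants: 15 (2R,3R,4aR,8aS)-4a-methyl-1,7-dioxo-3-(prop-1-en-2-yl)-1,2,3,4,4a,7,8,8a-octahydronaphthalen-2-yl (2R)-2-methylbutanoate
Product: 16 (1S,2R,3R,4aR,8aS)-1-hydroxy-4a-methyl-7-oxo-3-(prop-1-en-2-yl)-1,2,3,4,4a,7,8,8a-octahydronaphthalen-2-yl (2R)-2-methylbutanoate
Conditions: NaBH4, MeOH/CH2Cl2 (1:1), −78 °C
Reagents that add atoms: none
Why: Chemoselective borohydride 1,2-reduction of the saturated, α-acyloxy-activated C9 ketone beside the less electrophilic enone; axial hydride delivery is blocked by the syn-axial C4 carbon, so hydride enters equatorially and gives the axial (9S) alcohol cis to the C8 ester.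

**Step 9**
Reactants: 16 (1S,2R,3R,4aR,8aS)-1-hydroxy-4a-methyl-7-oxo-3-(prop-1-en-2-yl)-1,2,3,4,4a,7,8,8a-octahydronaphthalen-2-yl (2R)-2-methylbutanoate; 17 tigloyl chloride
Product: 18 (1S,2R,3R,4aR,8aS)-4a-methyl-2-{[(2R)-2-methylbutanoyl]oxy}-7-oxo-3-(prop-1-en-2-yl)-1,2,3,4,4a,7,8,8a-octahydronaphthalen-1-yl (2E)-2-methylbut-2-enoate
Conditions: pyridine, DMAP (cat.), CH2Cl2, 0 → 40 °C
Reagents that add atoms: tigloyl chloride 17, C/C=C(\C)C(Cl)=O
Why: DMAP-catalysed acylation of the hindered axial alcohol with the thermodynamically stable (E)-acyl chloride under weakly basic conditions, which retains the E geometry and disfavours migration of the equatorial C8 ester.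

**Step 10**
Reactants: 18 (1S,2R,3R,4aR,8aS)-4a-methyl-2-{[(2R)-2-methylbutanoyl]oxy}-7-oxo-3-(prop-1-en-2-yl)-1,2,3,4,4a,7,8,8a-octahydronaphthalen-1-yl (2E)-2-methylbut-2-enoate; 19 methyllithium
Product: 22 (1S,2R,3R,4aR,5S,8aS)-4a,5-dimethyl-2-{[(2R)-2-methylbutanoyl]oxy}-7-oxo-3-(prop-1-en-2-yl)decahydronaphthalen-1-yl (2E)-2-methylbut-2-enoate (target), via lithium dimethylcuprate 20 (not isolated), via lithium enolate 21 (not isolated)
Conditions: MeLi (3 equiv), CuI (1.5 equiv), Et2O, −78 → −40 °C; then aq. NH4Cl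
Reagents that add atoms: lithium dimethylcuprate 20, [Li+].C[Cu-]C
Why: Gilman conjugate addition to the β-unsubstituted enone: methyl is delivered to C4 on the convex face, anti to the axial C10–C9 bond (the usual trans-3,5 rule for cyclohexenones), placing the new methyl equatorial and cis to the angular methyl (4S), and the enolate is protonated on work-up; the esters do not react at low temperature.

**Compound list**
1 | p-cresol | Cc1ccc(O)cc1 | starting material
2 | allyltrimethylsilane | C=CC[Si](C)(C)C | starting material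
3 | 4-methyl-4-(prop-2-en-1-yl)cyclohexa-2,5-dien-1-one | C=CCC1(C)C=CC(=O)C=C1 | intermediate
4 | 2-methylbut-2-ene | CC=C(C)C | starting material
5 | 4-methyl-4-(3-methylbut-2-en-1-yl)cyclohexa-2,5-dien-1-one | CC(C)=CCC1(C)C=CC(=O)C=C1 | intermediate
6 | ethyl glyoxylate | CCOC(=O)C=O | starting material
7 | ethyl (2S,3R)-2-hydroxy-4-methyl-3-[(1-methyl-4-oxocyclohexa-2,5-dien-1-yl)methyl]pent-4-enoate | C=C(C)[C@@H](CC1(C)C=CC(=O)C=C1)[C@H](O)C(=O)OCC | intermediate
8 | (R)-2-methylbutanoic acid | CC[C@@H](C)C(=O)O | starting material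
9 | ethyl (2R,3R)-4-methyl-2-{[(2R)-2-methylbutanoyl]oxy}-3-[(1-methyl-4-oxocyclohexa-2,5-dien-1-yl)methyl]pent-4-enoate | C=C(C)[C@@H](CC1(C)C=CC(=O)C=C1)[C@@H](OC(=O)[C@H](C)CC)C(=O)OCC | intermediate
10 | trimethyltin hydroxide | C[Sn](C)(C)O | starting material
11 | trimethylstannyl (2R,3R)-4-methyl-2-{[(2R)-2-methylbutanoyl]oxy}-3-[(1-methyl-4-oxocyclohexa-2,5-dien-1-yl)methyl]pent-4-enoate | C=C(C)[C@@H](CC1(C)C=CC(=O)C=C1)[C@@H](OC(=O)[C@H](C)CC)C(=O)O[Sn](C)(C)C | intermediate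
12 | (2R,3R)-4-methyl-2-{[(2R)-2-methylbutanoyl]oxy}-3-[(1-methyl-4-oxocyclohexa-2,5-dien-1-yl)methyl]pent-4-enoic acid | C=C(C)[C@@H](CC1(C)C=CC(=O)C=C1)[C@@H](OC(=O)[C@H](C)CC)C(=O)O | intermediate
13 | N-(phenylselanyl)phthalimide | O=C1c2ccccc2C(=O)N1[Se]c1ccccc1 | starting material
14 | Se-phenyl (2R,3R)-4-methyl-2-{[(2R)-2-methylbutanoyl]oxy}-3-[(1-methyl-4-oxocyclohexa-2,5-dien-1-yl)methyl]pent-4-eneselenoate | C=C(C)[C@@H](CC1(C)C=CC(=O)C=C1)[C@@H](OC(=O)[C@H](C)CC)C(=O)[Se]c1ccccc1 | intermediate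
15 | (2R,3R,4aR,8aS)-4a-methyl-1,7-dioxo-3-(prop-1-en-2-yl)-1,2,3,4,4a,7,8,8a-octahydronaphthalen-2-yl (2R)-2-methylbutanoate | C=C(C)[C@H]1C[C@@]2(C)[C@H](CC(=O)C=C2)C(=O)[C@@H]1OC(=O)[C@H](C)CC | intermediate
16 | (1S,2R,3R,4aR,8aS)-1-hydroxy-4a-methyl-7-oxo-3-(prop-1-en-2-yl)-1,2,3,4,4a,7,8,8a-octahydronaphthalen-2-yl (2R)-2-methylbutanoate | C=C(C)[C@H]1C[C@@]2(C)[C@H](CC(=O)C=C2)[C@H](O)[C@@H]1OC(=O)[C@H](C)CC | intermediate
17 | tigloyl chloride, (2E)-2-methylbut-2-enoyl chloride | C/C=C(\C)C(Cl)=O | starting material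
18 | (1S,2R,3R,4aR,8aS)-4a-methyl-2-{[(2R)-2-methylbutanoyl]oxy}-7-oxo-3-(prop-1-en-2-yl)-1,2,3,4,4a,7,8,8a-octahydronaphthalen-1-yl (2E)-2-methylbut-2-enoate | C=C(C)[C@H]1C[C@@]2(C)[C@H](CC(=O)C=C2)[C@H](OC(=O)/C(C)=C/C)[C@@H]1OC(=O)[C@H](C)CC | intermediate
19 | methyllithium | [Li]C | starting material
20 | lithium dimethylcuprate | [Li+].C[Cu-]C | intermediate
21 | lithium enolate of 22 (C2–O–Li, C2=C3) | C=C(C)[C@H]1C[C@@]2(C)[C@H](CC([O-])=C[C@@H]2C)[C@H](OC(=O)/C(C)=C/C)[C@@H]1OC(=O)[C@H](C)CC.[Li+] | intermediate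
22 | (1S,2R,3R,4aR,5S,8aS)-4a,5-dimethyl-2-{[(2R)-2-methylbutanoyl]oxy}-7-oxo-3-(prop-1-en-2-yl)decahydronaphthalen-1-yl (2E)-2-methylbut-2-enoate | C=C(C)[C@H]1C[C@@]2(C)[C@H](CC(=O)C[C@@H]2C)[C@H](OC(=O)/C(C)=C/C)[C@@H]1OC(=O)[C@H](C)CC | target

**Totals and risks**
Total step count: 10. Longest linear sequence: 10 steps (1 → 22).

The three steps most likely to fail are 4, 7 and 10.

Step 4: the Mitsunobu reaction on the β-branched α-hydroxy ester may stall or give elimination. The fallback sets out from 7 and replaces the redox condensation by a discrete sulfonate displacement. Tf2O and 2,6-lutidine (CH2Cl2, −78 °C) give ethyl (2S,3R)-4-methyl-3-[(1-methyl-4-oxocyclohexa-2,5-dien-1-yl)methyl]-2-{[(trifluoromethyl)sulfonyl]oxy}pent-4-enoate F1. F1 is then displaced with the caesium salt of 8 (Cs2CO3, DMF, 0 °C) with SN2 inversion, and the route is rejoined at 9.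

Step 7: the α-acyloxy acyl radical may lose CO before it cyclises. The fallback sets out from 7 and closes ring B by polar NHC umpolung, keeping the C8 oxygen as a non-leaving silyl ether and inverting C8 afterwards.
- TBSOTf/2,6-lutidine gives ethyl (2S,3R)-2-[(tert-butyldimethylsilyl)oxy]-4-methyl-3-[(1-methyl-4-oxocyclohexa-2,5-dien-1-yl)methyl]pent-4-enoate F2.
- Excess DIBAL-H reduces both the ester and the dienone carbonyl to (2S,3R)-2-[(tert-butyldimethylsilyl)oxy]-3-[(4-hydroxy-1-methylcyclohexa-2,5-dien-1-yl)methyl]-4-methylpent-4-en-1-ol F3.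
- Dess–Martin periodinane re-oxidises both alcohols to (2S,3R)-2-[(tert-butyldimethylsilyl)oxy]-4-methyl-3-[(1-methyl-4-oxocyclohexa-2,5-dien-1-yl)methyl]pent-4-enal F4.
- A chiral aminoindanol-derived triazolium carbene (KHMDS, toluene, rt) effects the desymmetrising intramolecular Stetter reaction to (2S,3R,4aR,8aS)-2-[(tert-butyldimethylsilyl)oxy]-4a-methyl-3-(prop-1-en-2-yl)-3,4,4a,8a-tetrahydronaphthalene-1,7(2H,8H)-dione F5.
- HF·pyridine gives (2S,3R,4aR,8aS)-2-hydroxy-4a-methyl-3-(prop-1-en-2-yl)-3,4,4a,8a-tetrahydronaphthalene-1,7(2H,8H)-dione F6.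
- Mitsunobu esterification of the axial ketol F6 with 8 inverts C8 and rejoins the route at 15.

Step 10: the cuprate may prefer the other face of the cis-fused enone and give the C4 epimer. The fallback sets out from 18 and uses the same facial bias in the opposite sense.
- Me2CuLi/TMSCl gives the trimethylsilyl enol ether F7 (4-methyl, C2–OSiMe3, C2=C3; C4 configuration immaterial).
- Saegusa–Ito oxidation with Pd(OAc)2 in MeCN gives the β-methyl enone (1S,2R,3R,4aS,8aS)-4a,5-dimethyl-2-{[(2R)-2-methylbutanoyl]oxy}-7-oxo-3-(prop-1-en-2-yl)-1,2,3,4,4a,7,8,8a-octahydronaphthalen-1-yl (2E)-2-methylbut-2-enoate F8.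
- Copper hydride conjugate reduction (Stryker's reagent, PhH, rt) delivers hydride to C4 on the face that the cuprate had preferred, which leaves the methyl on the required face. The route is rejoined at 22.

**Further compounds**
F1 | step 4 | ethyl (2S,3R)-4-methyl-3-[(1-methyl-4-oxocyclohexa-2,5-dien-1-yl)methyl]-2-{[(trifluoromethyl)sulfonyl]oxy}pent-4-enoate | C=C(C)[C@@H](CC1(C)C=CC(=O)C=C1)[C@H](OS(=O)(=O)C(F)(F)F)C(=O)OCC
F2 | step 7 | ethyl (2S,3R)-2-[(tert-butyldimethylsilyl)oxy]-4-methyl-3-[(1-methyl-4-oxocyclohexa-2,5-dien-1-yl)methyl]pent-4-enoate | C=C(C)[C@@H](CC1(C)C=CC(=O)C=C1)[C@H](O[Si](C)(C)C(C)(C)C)C(=O)OCC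
F3 | step 7 | (2S,3R)-2-[(tert-butyldimethylsilyl)oxy]-3-[(4-hydroxy-1-methylcyclohexa-2,5-dien-1-yl)methyl]-4-methylpent-4-en-1-ol | C=C(C)[C@@H](CC1(C)C=CC(O)C=C1)[C@H](O[Si](C)(C)C(C)(C)C)CO
F4 | step 7 | (2S,3R)-2-[(tert-butyldimethylsilyl)oxy]-4-methyl-3-[(1-methyl-4-oxocyclohexa-2,5-dien-1-yl)methyl]pent-4-enal | C=C(C)[C@@H](CC1(C)C=CC(=O)C=C1)[C@H](O[Si](C)(C)C(C)(C)C)C=O
F5 | step 7 | (2S,3R,4aR,8aS)-2-[(tert-butyldimethylsilyl)oxy]-4a-methyl-3-(prop-1-en-2-yl)-3,4,4a,8a-tetrahydronaphthalene-1,7(2H,8H)-dione | C=C(C)[C@H]1C[C@@]2(C)[C@H](CC(=O)C=C2)C(=O)[C@H]1O[Si](C)(C)C(C)(C)C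
F6 | step 7 | (2S,3R,4aR,8aS)-2-hydroxy-4a-methyl-3-(prop-1-en-2-yl)-3,4,4a,8a-tetrahydronaphthalene-1,7(2H,8H)-dione | C=C(C)[C@H]1C[C@@]2(C)[C@H](CC(=O)C=C2)C(=O)[C@H]1O
F7 | step 10 | trimethylsilyl enol ether of 22 with C4 unassigned (C2–OSiMe3, C2=C3) | C=C(C)[C@H]1C[C@@]2(C)[C@H](CC(O[Si](C)(C)C)=CC2C)[C@H](OC(=O)/C(C)=C/C)[C@@H]1OC(=O)[C@H](C)CC
F8 | step 10 | (1S,2R,3R,4aS,8aS)-4a,5-dimethyl-2-{[(2R)-2-methylbutanoyl]oxy}-7-oxo-3-(prop-1-en-2-yl)-1,2,3,4,4a,7,8,8a-octahydronaphthalen-1-yl (2E)-2-methylbut-2-enoate | C=C(C)[C@H]1C[C@@]2(C)[C@H](CC(=O)C=C2C)[C@H](OC(=O)/C(C)=C/C)[C@@H]1OC(=O)[C@H](C)CC
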